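The runs were generated by integration from invented constants, and the scatter is random.

The pitfall in these flasks is to read the fall of X as conversion: by 15.0 h the birch run has lost 41.3% of its X, yet Z and Q together hold 22.2%.

all flasks: X 0.050 M

| flask | J | remark | time |
|---|---|---|---|
| birch | 0.042 M | run made earlier |  |
| cedar | 0.044 M | run made earlier |  |
| south | 0.0520 M |  | 30 h |
| north-east | 0.0680 M |  | 30 h |

| run | time / h | X / % | Q / % | Z / % |
|---|---|---|---|---|
| birch | 1.33 | 80.8 | 0.2 | 2.8 |
| birch | 2.00 | 75.6 | 0.2 | 3.9 |
| birch | 3.00 | 71.8 | 1.3 | 6.4 |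
| birch | 5.00 | 67.4 | 0.5 | 8.5 |
| birch | 10.0 | 61.7 | 2.7 | 13.8 |
| birch | 15.0 | 58.7 | 4.9 | 17.3 |
| cedar | 2.50 | 73.3 | 1.0 | 6.1 |
| cedar | 5.00 | 67.4 | 1.0 | 9.1 |
| cedar | 8.00 | 63.8 | 1.6 | 12.3 |
| cedar | 10.0 | 62.0 | 2.6 | 14.9 |
| cedar | 12.0 | 60.3 | 3.7 | 15.2 |
| cedar | 15.0 | 56.2 | 6.3 | 17.2 |

(standard deviation of a reading: 0.5 percentage points)

- which of these there is most of at the end, counted by the X in it, south (X / Q / Z)
- which of these there is most of at the end, counted by the X in it, north-east (X / Q / Z)
- the largest of these amounts at the end, in percent of the X charged, south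
- the largest of these amounts at the end, in percent of the X charged, north-east

- a reading of X is of its free form alone

So two things must be separated. The pool is whatever Z and Q have not taken, free X plus an unseen form. In birch it stands at 77.8% at 15.0 h, and free X is 75.4% of it, against 77.8% at 3.00 h, so that share is taken as steady. Counting one J per Z and two per Q gives birch a mean J of 0.0352 M, and hence 0.475 M⁻¹ h⁻¹: the pool constant, the fall in the logarithm of the pool per unit of mean J and time. At a given level of J the pool decays as a pseudo-first-order quantity.

J never exceeds its charge, which bounds free X from below: 36.0% in south, 28.6% in north-east. Holding J at 50.0% of charge throughout is too little, since cedar keeps 66.1% at 15.0 h; that gives upper bounds of 52.1% and 46.5%. My own tightening takes a mean J of 75.0% of charge, giving 43.3% and 36.5%. North-east then has 51.7% converted, and one form would need 70.6% of that to pass X. Of the Z and Q in cedar, Z holds 73.2% at the last reading, down from 85.1% at 10.0 h, and what Z loses in share Q gains, so this reckoning expects neither form to hold that much at 30 h and puts X first.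

The forecast, built on “a quickly formed, unseen adduct”, says X at 49% for south and X at 41% for north-east: inside both brackets, above my tightened values .

South ends with X first at 44.8%, north-east with X first at 38.4%, its Q at 24.2%.

    X + J ⇌ L + Z (K = 11.0, k = 0.629 M⁻¹ h⁻¹)
    Z + J ⇌ L + Q (K = 9.29, k = 1.02 M⁻¹ h⁻¹)
    X ⇌ E (K = 0.340, k = 0.193 h⁻¹)

The unseen form is E, at 13.4% in north-east. The same flask with 0.17 M of J gets the same reckoning: from 6.69% at full charge to 22.5% at 50.0%, tightened to 12.3%. That flask keeps 57% of its J, and ends with Q at 65.4% and X at 13.7%.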